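**Retrosynthetic overview**
1. Numbering: decalin as in labdanes (ring A = C-1 to C-5 and C-10, ring B = C-5 to C-10); tether C-11/C-12; C-13 = formyl-bearing alkene carbon; C-14 = its CH partner; C-15 = CH2; ring C (butenolide) = O–C-16(H)–C-17(CH2OH)=C-18–C-19(=O).
2. Key disconnection C-12–C-13: Negishi coupling of the primary alkylzinc iodide 15 (from homodrimenyl iodide 4) with the (Z)-α-iodoenal 14; the acidic work-up of the same operation removes the silyl group and gives the target.
3. Enabling feature: C-13 is the sp2 α-carbon of an enal, so it can carry iodine with fixed Z geometry and a formyl-activated C–I bond; C-12 is a primary carbon insulated by C-11 from the inert tetrasubstituted C-8=C-9 alkene of ring B, so its zinc reagent has no β-leaving group.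
4. Fragment 1: rings A and B come intact from (+)-sclareolide (lactone opening with dehydration to C-8=C-9, reduction, iodination). Fragment 2: 3-furanmethanol is oxidized with singlet oxygen, the lactol is opened to a (Z)-formyl ester, catalytic asymmetric allylboration sets C-16, then cross-metathesis and α-iodination follow.
5. Ring order: rings A/B (chiral pool) → ring C (formed in step 5, opened in step 6, re-closed in step 7) → no ring is formed in the key step.

Key step: step 10

Assumption: (R)-TRIP is taken to direct allyl transfer from the pinacol allylboronate to the Re face of aldehyde 9, as it does with aryl and α,β-unsaturated aldehydes; if the sense were opposite, (S)-TRIP would be used.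

**Route**

Step 1
Reactants: 1 (+)-sclareolide
Product: 2 methyl 2-[(4aS,8aS)-2,5,5,8a-tetramethyl-3,4,4a,5,6,7,8,8a-octahydronaphthalen-1-yl]acetate
Conditions: conc. H2SO4, MeOH, 65 °C; chromatography on AgNO3-impregnated silica
Reagents that add atoms: methanol (CO)
Why: Acid-catalysed lactone methanolysis with E1 loss of the tertiary C-8 oxygen under equilibrating conditions should favour the tetrasubstituted C-8=C-9 alkene, the methyl ester blocks relactonization, C-5 and C-10 are untouched, and minor alkene isomers would be removed on the silver-doped silica.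

Step 2
Reactants: 2 methyl ester
Product: 3 2-[(4aS,8aS)-2,5,5,8a-tetramethyl-3,4,4a,5,6,7,8,8a-octahydronaphthalen-1-yl]ethanol
Conditions: LiAlH4, THF, 0 °C
Reagents that add atoms: none
Why: Hydride reduction of the ester to the primary alcohol should leave the unactivated tetrasubstituted alkene untouched.

Step 3
Reactants: 3 homodrimenol
Product: 4 (4aS,8aS)-1-(2-iodoethyl)-2,5,5,8a-tetramethyl-3,4,4a,5,6,7,8,8a-octahydronaphthalene
Conditions: I2, PPh3, imidazole, CH2Cl2, 0 to 23 °C
Reagents that add atoms: iodine (II)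
Why: Appel-type iodination converts the unhindered primary alcohol into the iodide by SN2 displacement under buffered conditions that should not move the alkene.

Step 4
Reactants: 5 furan-3-ylmethanol
Product: 6 tert-butyl(furan-3-ylmethoxy)dimethylsilane
Conditions: TBSCl, imidazole, DMF, 23 °C
Reagents that add atoms: tert-butyldimethylsilyl chloride (CC(C)(C)[Si](C)(C)Cl)
Why: Imidazole-assisted silylation masks the primary hydroxyl so that it cannot interfere with the aldehyde and lactone chemistry that follows.

Step 5
Reactants: 6 silyl ether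
Product: 8 4-{[(tert-butyldimethylsilyl)oxy]methyl}-5-hydroxyfuran-2(5H)-one, via endoperoxide 7 (not isolated)
Conditions: O2, rose bengal (cat.), visible light, iPr2NEt, CH2Cl2, −78 °C
Reagents that add atoms: dioxygen (O=O)
Why: [4+2] addition of singlet oxygen to the furan followed by Kornblum–DeLaMare rearrangement, in which the hindered amine removes the bridgehead hydrogen remote from the substituent, should place the carbonyl distal and the lactol carbon next to the substituted carbon; the lactol centre is racemic and is erased in step 6.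

Step 6
Reactants: 8 hydroxybutenolide
Product: 9 methyl (2Z)-4-[(tert-butyldimethylsilyl)oxy]-3-formylbut-2-enoate
Conditions: MeI, K2CO3, DMF, 0 °C
Reagents that add atoms: iodomethane (CI)
Why: Base opens the pseudo-acid to its ring-derived (Z)-4-oxo-2-enoate, and SN2 O-methylation of the carboxylate frees the aldehyde while keeping the cis ester needed for later lactonization.

Step 7
Reactants: 9 formyl ester
Product: 12 (5R)-5-allyl-4-{[(tert-butyldimethylsilyl)oxy]methyl}furan-2(5H)-one, via borate ester 10 (not isolated), via hydroxy ester 11 (not isolated)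
Conditions: allylB(pin), (R)-TRIP (5 mol %), toluene, −30 °C; aqueous work-up; PPTS (cat.), CH2Cl2, 23 °C
Reagents that add atoms: 2-allyl-4,4,5,5-tetramethyl-1,3,2-dioxaborolane (C=CCB1OC(C)(C)C(C)(C)O1)
Why: Chiral phosphoric acid-catalysed allylboration through a chair six-membered transition state should deliver the allyl group to the Re face of the aldehyde and so set the (R)-carbinol (C-16), after which the cis ester lactonizes to the butenolide.

Step 8
Reactants: 12 allyl butenolide
Product: 13 (2E)-4-[(2R)-3-{[(tert-butyldimethylsilyl)oxy]methyl}-5-oxo-2,5-dihydrofuran-2-yl]but-2-enal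
Conditions: crotonaldehyde (5 equiv), second-generation Hoveyda–Grubbs catalyst (5 mol %), CH2Cl2, 40 °C
Reagents that add atoms: (E)-but-2-enal (C/C=C/C=O)
Why: Olefin cross-metathesis of the terminal alkene with excess crotonaldehyde should give the thermodynamically favoured (E)-enal, the trisubstituted electron-poor butenolide alkene being inert to the ruthenium carbene.

Step 9
Reactants: 13 enal
Product: 14 (2Z)-2-iodo-4-[(2R)-3-{[(tert-butyldimethylsilyl)oxy]methyl}-5-oxo-2,5-dihydrofuran-2-yl]but-2-enal
Conditions: I2, pyridine, DMAP (cat.), CH2Cl2, 0 to 23 °C, dark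
Reagents that add atoms: iodine (II)
Why: Amine-mediated α-iodination (conjugate addition of the amine, iodination, elimination) should occur only at the enal, whose β-carbon is monosubstituted whereas that of the butenolide is fully substituted, and the addition–elimination path gives the thermodynamically preferred Z isomer with iodine cis to C-15.

Step 10
Reactants: 4 homodrimenyl iodide, 14 (Z)-α-iodoenal
Product: 17 (2E)-4-[(2R)-3-(hydroxymethyl)-5-oxo-2,5-dihydrofuran-2-yl]-2-{2-[(4aS,8aS)-2,5,5,8a-tetramethyl-3,4,4a,5,6,7,8,8a-octahydronaphthalen-1-yl]ethyl}but-2-enal, via alkylzinc iodide 15 (not isolated), via silyl ether 16 (not isolated)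
Conditions: (a) 4, Zn dust (activated with BrCH2CH2Br and Me3SiCl), LiCl, THF, 40 °C, excess zinc removed; (b) 14, PdCl2(dppf) (5 mol %), THF, 0 to 23 °C; (c) 1 M HCl, THF, 23 °C
Reagents that add atoms: none
Why: LiCl-assisted insertion of zinc into the primary C–I bond of 4 gives 15; zerovalent palladium formed from PdCl2(dppf) adds oxidatively to the C-13–I bond of 14, alkyl transfer from zinc and reductive elimination forge C-12–C-13, and the aqueous HCl work-up hydrolyses the silyl ether of 16 to 17. The closest known reaction type is the Negishi coupling of primary alkylzinc halides with alkenyl iodides, α-iodo enones included, which runs with retention of alkene geometry. No ring is closed and no stereocentre is created; the only stereo-element set is the C-13=C-14 geometry, controlled by the Z geometry of 14, so that C-12 takes the place of iodine and the formyl group ends trans to C-15 (E). The step needs chemoselectivity for the C–I bond over the aldehyde, over the enal and butenolide acceptors and over β-hydride loss from the alkylpalladium; the low nucleophilicity of the alkylzinc iodide, the formyl-activated C(sp2)–I bond and the wide-bite-angle dppf ligand should secure it. Because no base is present, the acidic C-15 hydrogens (whose removal would expel the lactone carboxylate) and the epimerizable C-16 centre stay untouched, and the tetrasubstituted C-8=C-9 alkene, insulated from zinc by C-11, neither inserts nor migrates. In one operation the step joins the C16 and C9 halves, completes the C25 skeleton at its final oxidation level and releases the unprotected target.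

**Compound list**
1 | (+)-sclareolide, (3aR,5aS,9aS,9bR)-3a,6,6,9a-tetramethyldecahydronaphtho[2,1-b]furan-2(1H)-one | C[C@]12CCCC([C@@H]1CC[C@@]3([C@@H]2CC(=O)O3)C)(C)C | starting material
2 | methyl 2-[(4aS,8aS)-2,5,5,8a-tetramethyl-3,4,4a,5,6,7,8,8a-octahydronaphthalen-1-yl]acetate | CC1=C(CC(=O)OC)[C@@]2(C)CCCC(C)(C)[C@@H]2CC1 | intermediate
3 | 2-[(4aS,8aS)-2,5,5,8a-tetramethyl-3,4,4a,5,6,7,8,8a-octahydronaphthalen-1-yl]ethanol | CC1=C(CCO)[C@@]2(C)CCCC(C)(C)[C@@H]2CC1 | intermediate
4 | (4aS,8aS)-1-(2-iodoethyl)-2,5,5,8a-tetramethyl-3,4,4a,5,6,7,8,8a-octahydronaphthalene | CC1=C(CCI)[C@@]2(C)CCCC(C)(C)[C@@H]2CC1 | intermediate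
5 | furan-3-ylmethanol | OCc1ccoc1 | starting material
6 | tert-butyl(furan-3-ylmethoxy)dimethylsilane | CC(C)(C)[Si](C)(C)OCc1ccoc1 | intermediate
7 | 5-{[(tert-butyldimethylsilyl)oxy]methyl}-2,3,7-trioxabicyclo[2.2.1]hept-5-ene (racemic, not isolated) | CC(C)(C)[Si](C)(C)OCC1=CC2OOC1O2 | intermediate
8 | 4-{[(tert-butyldimethylsilyl)oxy]methyl}-5-hydroxyfuran-2(5H)-one (racemic lactol) | CC(C)(C)[Si](C)(C)OCC1=CC(=O)OC1O | intermediate
9 | methyl (2Z)-4-[(tert-butyldimethylsilyl)oxy]-3-formylbut-2-enoate | COC(=O)/C=C(\C=O)CO[Si](C)(C)C(C)(C)C | intermediate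
10 | methyl (2Z,4R)-3-{[(tert-butyldimethylsilyl)oxy]methyl}-4-[(4,4,5,5-tetramethyl-1,3,2-dioxaborolan-2-yl)oxy]hepta-2,6-dienoate (not isolated) | COC(=O)/C=C(\[C@H](OB1OC(C)(C)C(C)(C)O1)CC=C)CO[Si](C)(C)C(C)(C)C | intermediate
11 | methyl (2Z,4R)-3-{[(tert-butyldimethylsilyl)oxy]methyl}-4-hydroxyhepta-2,6-dienoate (not isolated) | COC(=O)/C=C(\[C@H](O)CC=C)CO[Si](C)(C)C(C)(C)C | intermediate
12 | (5R)-5-allyl-4-{[(tert-butyldimethylsilyl)oxy]methyl}furan-2(5H)-one | C=CC[C@H]1OC(=O)C=C1CO[Si](C)(C)C(C)(C)C | intermediate
13 | (2E)-4-[(2R)-3-{[(tert-butyldimethylsilyl)oxy]methyl}-5-oxo-2,5-dihydrofuran-2-yl]but-2-enal | O=C/C=C/C[C@H]1OC(=O)C=C1CO[Si](C)(C)C(C)(C)C | intermediate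
14 | (2Z)-2-iodo-4-[(2R)-3-{[(tert-butyldimethylsilyl)oxy]methyl}-5-oxo-2,5-dihydrofuran-2-yl]but-2-enal | O=C/C(I)=C/C[C@H]1OC(=O)C=C1CO[Si](C)(C)C(C)(C)C | intermediate
15 | {2-[(4aS,8aS)-2,5,5,8a-tetramethyl-3,4,4a,5,6,7,8,8a-octahydronaphthalen-1-yl]ethyl}zinc iodide (not isolated) | CC1=C(CC[Zn]I)[C@@]2(C)CCCC(C)(C)[C@@H]2CC1 | intermediate
16 | tert-butyldimethylsilyl ether of the target at the hydroxymethyl group (not isolated) | CC1=C(CC/C(C=O)=C\C[C@H]2OC(=O)C=C2CO[Si](C)(C)C(C)(C)C)[C@@]2(C)CCCC(C)(C)[C@@H]2CC1 | intermediate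
17 | (2E)-4-[(2R)-3-(hydroxymethyl)-5-oxo-2,5-dihydrofuran-2-yl]-2-{2-[(4aS,8aS)-2,5,5,8a-tetramethyl-3,4,4a,5,6,7,8,8a-octahydronaphthalen-1-yl]ethyl}but-2-enal | CC1=C(CC/C(C=O)=C\C[C@H]2OC(=O)C=C2CO)[C@@]2(C)CCCC(C)(C)[C@@H]2CC1 | target

**Step count and risks**
Total steps: 10. Longest linear sequence: 7 steps (steps 4 to 10, from furan-3-ylmethanol); the sclareolide branch is 4 steps (steps 1 to 3 and 10).

Steps most likely to fail:

1. Step 10. What may go wrong: reduction of the C–I bond of 14 by halogen–zinc exchange, addition of the organozinc to the aldehyde, or β-hydride loss from the alkylpalladium before reductive elimination. Fallback: the route sets out from 4 and rejoins at 16, using 12 in place of 14. Iodide 4 is alkylated with the lithium aza-enolate of N-cyclohexylacetaldimine (LDA, THF, −78 to 0 °C), which forms C-12–C-13 and gives N-cyclohexyl-4-[(4aS,8aS)-2,5,5,8a-tetramethyl-3,4,4a,5,6,7,8,8a-octahydronaphthalen-1-yl]butan-1-imine F1. Hydrolysis with aqueous oxalic acid gives 4-[(4aS,8aS)-2,5,5,8a-tetramethyl-3,4,4a,5,6,7,8,8a-octahydronaphthalen-1-yl]butanal F2. Mannich-type α-methylenation (aqueous formaldehyde, pyrrolidine and propionic acid as catalysts, iPrOH, 45 °C) gives 2-methylidene-4-[(4aS,8aS)-2,5,5,8a-tetramethyl-3,4,4a,5,6,7,8,8a-octahydronaphthalen-1-yl]butanal F3. Cross-metathesis of F3 with 12 (second-generation Hoveyda–Grubbs catalyst, CH2Cl2, 40 °C) should then give the (E)-trisubstituted enal 16, which is desilylated as in step 10.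

2. Step 9. What may go wrong: amine-induced deprotonation at C-15 with expulsion of the lactone carboxylate (ring opening), epimerization at C-16, or stalled iodination of the acyclic enal. Fallback: the route sets out from 13 and rejoins at 16. Bromine is added to the enal alkene (Br2, CH2Cl2, −78 °C) to give 2,3-dibromo-4-[(2R)-3-{[(tert-butyldimethylsilyl)oxy]methyl}-5-oxo-2,5-dihydrofuran-2-yl]butanal F4. Brief dehydrobromination (Et3N, −78 to 0 °C) gives (2Z)-2-bromo-4-[(2R)-3-{[(tert-butyldimethylsilyl)oxy]methyl}-5-oxo-2,5-dihydrofuran-2-yl]but-2-enal F5. F5 is coupled with 15 under the conditions of step 10 (Pd(OAc)2 with SPhos if oxidative addition is slow) to give 16.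

3. Step 7. What may go wrong: poor facial selectivity in the allyl transfer to this ester-bearing aldehyde, or Z-to-E isomerization of 9 before the lactone closes. Fallback: the route sets out from 9 and rejoins at 11. Catalyst control by the Brønsted acid is replaced by a chiral Lewis acid with an open transition state, a Keck allylation: allyltributylstannane, Ti(OiPr)4 and the BINOL antipode that directs Re-face attack, CH2Cl2, −20 °C. This gives methyl (2Z,4R)-3-{[(tert-butyldimethylsilyl)oxy]methyl}-4-[(tributylstannyl)oxy]hepta-2,6-dienoate F6, which is hydrolysed on work-up to 11.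

Further compounds
F1 | step 10 | N-cyclohexyl-4-[(4aS,8aS)-2,5,5,8a-tetramethyl-3,4,4a,5,6,7,8,8a-octahydronaphthalen-1-yl]butan-1-imine | CC1=C(CCCC=NC3CCCCC3)[C@@]2(C)CCCC(C)(C)[C@@H]2CC1
F2 | step 10 | 4-[(4aS,8aS)-2,5,5,8a-tetramethyl-3,4,4a,5,6,7,8,8a-octahydronaphthalen-1-yl]butanal | CC1=C(CCCC=O)[C@@]2(C)CCCC(C)(C)[C@@H]2CC1
F3 | step 10 | 2-methylidene-4-[(4aS,8aS)-2,5,5,8a-tetramethyl-3,4,4a,5,6,7,8,8a-octahydronaphthalen-1-yl]butanal | CC1=C(CCC(=C)C=O)[C@@]2(C)CCCC(C)(C)[C@@H]2CC1
F4 | step 9 | 2,3-dibromo-4-[(2R)-3-{[(tert-butyldimethylsilyl)oxy]methyl}-5-oxo-2,5-dihydrofuran-2-yl]butanal | O=CC(Br)C(Br)C[C@H]1OC(=O)C=C1CO[Si](C)(C)C(C)(C)C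
F5 | step 9 | (2Z)-2-bromo-4-[(2R)-3-{[(tert-butyldimethylsilyl)oxy]methyl}-5-oxo-2,5-dihydrofuran-2-yl]but-2-enal | O=C/C(Br)=C/C[C@H]1OC(=O)C=C1CO[Si](C)(C)C(C)(C)C
F6 | step 7 | methyl (2Z,4R)-3-{[(tert-butyldimethylsilyl)oxy]methyl}-4-[(tributylstannyl)oxy]hepta-2,6-dienoate | COC(=O)/C=C(\[C@H](O[Sn](CCCC)(CCCC)CCCC)CC=C)CO[Si](C)(C)C(C)(C)C
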